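Ring B is an 8-hydroxy tetrahydroisoquinoline whose nitrogen lies between two methyl-bearing carbons, C1 and C3, in a trans relation, which lets both centres be installed on an acyclic sulfonamide ahead of ring formation. The route therefore cuts C4a–C8a and C7–C8: one gold-catalysed furan–alkyne reaction closes the nitrogen ring and the benzene ring of ring B and moves the furan oxygen to C8. Its precursor is a 2-alkyl-3-naphthyl furan carrying an electron-poor mesylate on O4 and an N-nosyl (R,R)-N-(but-3-yn-2-yl)aminopropyl tether. A Suzuki coupling then adds the ring A–naphthalene boronate, and base and acid steps free the phenols and close the ring A imine.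

Key step: step 15

Assumption: the SMILES fixes three stereocentres (C1 and C3 of ring B, C3 of ring A, all R) and no biaryl axis, so the two hindered isoquinoline–naphthalene axes are left uncontrolled; 26 and 38 are expected as atropisomer pairs to be separated or carried on.

Locants and shorthand: rings A and B are numbered as isoquinolines (C1, N2, C3, C4, C4a, C5–C8, C8a). ClNap = 3-chloro-5-methoxy-4-(methoxymethoxy)-7-methylnaphthalen-1-yl. Ns = 2-nitrobenzenesulfonyl, Ms = methanesulfonyl, MOM = methoxymethyl, Boc = tert-butoxycarbonyl.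

**Naphthalene boronate (steps 1–6)**

Step 1
Reactants: 1 (E)-but-2-enoyl chloride; 2 diethylamine
Product: 3 (E)-N,N-diethylbut-2-enamide
Conditions: Et2NH (2.2 equiv), CH2Cl2, 0 °C
Reagents that add atoms: none
Why: Acylation of a secondary amine by an acid chloride (Schotten–Baumann type) is dependable, the second equivalent of amine binding the HCl.

Step 2
Reactants: 3 (E)-N,N-diethylbut-2-enamide; 4 1-bromo-3-methoxy-5-methylbenzene
Product: 6 8-methoxy-6-methylnaphthalen-1-ol, via lithium dienolate 5 (not isolated)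
Conditions: LDA (3.5 equiv), THF, −78 °C, 3 then 4; warm to 23 °C; aq. NH4Cl
Reagents that add atoms: none
Why: Aryne annulation with an amide dienolate: LDA forms dienolate 5 and, by removing the proton between Br and OMe of 4, 3-methoxy-5-methylbenzyne, which 5 attacks through its γ-carbon at the aryne carbon remote from OMe so that the aryl anion next to OMe closes on the amide carbonyl and the new ring aromatises to the naphthol with OH peri to OMe.

Step 3
Reactants: 6 8-methoxy-6-methylnaphthalen-1-ol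
Product: 7 4-bromo-8-methoxy-6-methylnaphthalen-1-ol
Conditions: NBS (1.0 equiv), MeCN, −20 °C
Reagents that add atoms: N-bromosuccinimide, O=C1CCC(=O)N1Br
Why: Electrophilic aromatic bromination of a free 1-naphthol in MeCN should go para to the hydroxyl, whose hydrogen bond to the peri methoxy group is expected to hinder ortho delivery, and the phenolic ring is far more reactive than the anisole ring.

Step 4
Reactants: 7 4-bromo-8-methoxy-6-methylnaphthalen-1-ol
Product: 8 4-bromo-2-chloro-8-methoxy-6-methylnaphthalen-1-ol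
Conditions: NCS (1.05 equiv), i-Pr2NH (10 mol%), CH2Cl2, 0 → 23 °C
Reagents that add atoms: N-chlorosuccinimide, O=C1CCC(=O)N1Cl
Why: With the para position blocked, amine-mediated electrophilic chlorination of the naphthol can only take the ortho carbon C2, which becomes the site of the naphthalene–naphthalene coupling.

Step 5
Reactants: 8 4-bromo-2-chloro-8-methoxy-6-methylnaphthalen-1-ol
Product: 9 4-bromo-2-chloro-8-methoxy-1-(methoxymethoxy)-6-methylnaphthalene
Conditions: NaH, MOMCl, DMF, 0 °C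
Reagents that add atoms: chloromethyl methyl ether, COCCl
Why: Williamson-type O-alkylation of the sodium naphtholate by the reactive chloromethyl ether protects the hindered hydroxyl as an acetal that withstands base and palladium chemistry.

Step 6
Reactants: 9 4-bromo-2-chloro-8-methoxy-1-(methoxymethoxy)-6-methylnaphthalene
Product: 10 2-(ClNap)-4,4,5,5-tetramethyl-1,3,2-dioxaborolane
Conditions: B2pin2, Pd(dppf)Cl2 (5 mol%), KOAc, 1,4-dioxane, 90 °C
Reagents that add atoms: bis(pinacolato)diboron, CC1(C)OB(OC1(C)C)B1OC(C)(C)C(C)(C)O1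
Why: Miyaura borylation, in which zerovalent palladium formed in situ inserts into the C–Br bond much faster than into the electron-rich ortho-substituted C–Cl bond, so the chloride is kept for later.

**Ring B precursor and key step (steps 7–15)**

Step 7
Reactants: 11 (S)-pent-4-yn-2-ol; 12 2-[(tert-butyldimethylsilyl)oxy]-N-methoxy-N-methylacetamide
Product: 14 (6S)-1-[(tert-butyldimethylsilyl)oxy]-6-hydroxyhept-3-yn-2-one, via dilithio alkynolate 13 (not isolated)
Conditions: n-BuLi (2.1 equiv), THF, −78 °C; then 12, −78 → 0 °C; aq. NH4Cl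
Reagents that add atoms: none
Why: Weinreb ketone synthesis, in which the acetylide carbon of the O,C-dianion adds to the N-methoxy-N-methylamide and the chelated adduct releases the ynone only on work-up, so no second addition occurs and the carbinol centre is untouched.

Step 8
Reactants: 14 (6S)-1-[(tert-butyldimethylsilyl)oxy]-6-hydroxyhept-3-yn-2-one
Product: 16 5-[(2S)-2-hydroxypropyl]furan-3(2H)-one, via dihydroxy ynone 15 (not isolated)
Conditions: TBAF (1.1 equiv), THF, 0 → 23 °C
Reagents that add atoms: none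
Why: Fluoride cleaves the silyl ether and the freed primary alkoxide adds 5-endo-dig to the ynone β-carbon (oxa-Michael cyclisation), the established hydroxy-ynone route to 3(2H)-furanones.

Step 9
Reactants: 16 5-[(2S)-2-hydroxypropyl]furan-3(2H)-one; 17 tert-butyl N-[(2-nitrophenyl)sulfonyl]carbamate
Product: 18 tert-butyl N-[(2-nitrophenyl)sulfonyl]-N-[(2R)-1-(4-oxo-4,5-dihydrofuran-2-yl)propan-2-yl]carbamate
Conditions: PPh3, DIAD, THF, 0 → 23 °C
Reagents that add atoms: none
Why: Fukuyama–Mitsunobu reaction, in which the strongly acidic N-Boc sulfonamide displaces the phosphonium-activated secondary alcohol by SN2 with inversion, turning the (S)-carbinol into the (R)-configured C–N centre that becomes C3 of ring B.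

Step 10
Reactants: 18 tert-butyl N-[(2-nitrophenyl)sulfonyl]-N-[(2R)-1-(4-oxo-4,5-dihydrofuran-2-yl)propan-2-yl]carbamate
Product: 19 2-nitro-N-[(2R)-1-(4-oxo-4,5-dihydrofuran-2-yl)propan-2-yl]benzenesulfonamide
Conditions: TFA/CH2Cl2 (1:4), 0 → 23 °C
Reagents that add atoms: none
Why: Acidolysis of the tert-butyl carbamate leaves the sulfonamide N–H needed for the second N-alkylation, and the vinylogous ester of the furanone tolerates acid.

Step 11
Reactants: 19 2-nitro-N-[(2R)-1-(4-oxo-4,5-dihydrofuran-2-yl)propan-2-yl]benzenesulfonamide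
Product: 20 N-[(2R)-1-(3-iodo-4-oxo-4,5-dihydrofuran-2-yl)propan-2-yl]-2-nitrobenzenesulfonamide
Conditions: NIS (1.05 equiv), MeCN, 0 → 23 °C
Reagents that add atoms: N-iodosuccinimide, O=C1CCC(=O)N1I
Why: The α-carbon of the vinylogous ester is its nucleophilic position, so electrophilic iodination there (α-iodination of a β-alkoxy enone) provides the vinyl iodide for cross-coupling.

Step 12
Reactants: 20 N-[(2R)-1-(3-iodo-4-oxo-4,5-dihydrofuran-2-yl)propan-2-yl]-2-nitrobenzenesulfonamide; 10 2-(ClNap)-4,4,5,5-tetramethyl-1,3,2-dioxaborolane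
Product: 21 N-[(2R)-1-[3-(ClNap)-4-oxo-4,5-dihydrofuran-2-yl]propan-2-yl]-2-nitrobenzenesulfonamide
Conditions: Pd(dppf)Cl2 (5 mol%), K3PO4, 1,4-dioxane/H2O (9:1), 60 °C
Reagents that add atoms: none
Why: Suzuki–Miyaura coupling of an α-iodo enone is fast with this divalent palladium precatalyst, which does not activate the hindered aryl chloride of 10, and it forms the bond that becomes the C5–naphthalene bond of ring B.

Step 13
Reactants: 21 N-[(2R)-1-[3-(ClNap)-4-oxo-4,5-dihydrofuran-2-yl]propan-2-yl]-2-nitrobenzenesulfonamide; 22 (S)-but-3-yn-2-ol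
Product: 23 N-[(2R)-but-3-yn-2-yl]-N-[(2R)-1-[3-(ClNap)-4-oxo-4,5-dihydrofuran-2-yl]propan-2-yl]-2-nitrobenzenesulfonamide
Conditions: PPh3, DIAD, toluene, 0 → 23 °C
Reagents that add atoms: none
Why: Fukuyama–Mitsunobu N-alkylation, in which the nosylamide anion displaces the activated propargylic alcohol by SN2 with inversion, so the (S)-alcohol gives the (R)-configured carbon that becomes C1, the sulfonamide N–H being far more acidic than the furanone CH2.

Step 14
Reactants: 23 N-[(2R)-but-3-yn-2-yl]-N-[(2R)-1-[3-(ClNap)-4-oxo-4,5-dihydrofuran-2-yl]propan-2-yl]-2-nitrobenzenesulfonamide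
Product: 25 5-[(2R)-2-[N-[(2R)-but-3-yn-2-yl]-2-nitrobenzenesulfonamido]propyl]-4-(ClNap)furan-3-yl methanesulfonate, via lithium furanolate 24 (not isolated)
Conditions: LiHMDS (1.05 equiv), THF, −78 °C; then Ms2O, −78 → 0 °C
Reagents that add atoms: methanesulfonic anhydride, CS(=O)(=O)OS(C)(=O)=O
Why: Deprotonation of the furanone CH2 gives the aromatic furan-3-olate, whose oxygen is sulfonylated by the hard anhydride (enol sulfonate formation), the much less acidic alkyne C–H being left alone by one equivalent of amide base at −78 °C.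

Step 15
Reactants: 25 5-[(2R)-2-[N-[(2R)-but-3-yn-2-yl]-2-nitrobenzenesulfonamido]propyl]-4-(ClNap)furan-3-yl methanesulfonate
Product: 26 (1R,3R)-5-(ClNap)-8-hydroxy-1,3-dimethyl-2-(2-nitrobenzenesulfonyl)-1,2,3,4-tetrahydroisoquinolin-6-yl methanesulfonate
Conditions: AuCl3 (5 mol%), MeCN, 23 °C
Reagents that add atoms: none
Why: AuCl3 (trivalent gold) activates the terminal alkyne, the side-chain-bearing furan carbon attacks its internal carbon, and the resulting cyclopropyl gold carbenoid opens to a dienal carbenoid whose carbonyl oxygen closes to an oxepine in equilibrium with its arene oxide, which opens and loses a proton to give the phenol. The closest known reaction type is the gold-catalysed furan–yne phenol synthesis that turns N-sulfonyl N-propargyl 2-furylethylamines into 8-hydroxytetrahydroisoquinolines. The nitrogen ring closes by 6-exo-dig attack of the furan on the alkyne (C4a–C8a), and the benzene ring closes by 6π electrocyclisation of the oxepine to the arene oxide (C7–C8, former furan CH to alkyne terminus). No stereocentre is made, C1 and C3 being carried unchanged from the chain, and only the C5–naphthalene axis becomes fixed, without control. The step needs oxygen at C8 and not at C7: breaking the C7–O bond of the arene oxide spreads charge over C7, C5 and C8a, whereas breaking C8–O would put charge on C6, which an oxygen π-donor there would favour, so C6 carries a mesylate that withdraws this stabilisation and lets the opening follow the parent reaction. Attack by the furan and not by the electron-rich naphthalene is secured by ring size, since only the furan reaches the alkyne through a six-membered transition state.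

**Ring A–naphthalene boronate (steps 16–23)**

Step 16
Reactants: 27 5-bromobenzene-1,3-diol
Product: 28 1-(2-bromo-4,6-dihydroxyphenyl)ethan-1-one
Conditions: AcOH, BF3·OEt2, 90 °C; then aq. NaOAc
Reagents that add atoms: acetic acid, CC(=O)O
Why: Friedel–Crafts acylation of a 5-substituted resorcinol takes place at C4, para to one hydroxyl and ortho to the other, as in the acetylation of orcinol, and supplies C1 of ring A with its methyl group.

Step 17
Reactants: 29 tert-butyl N-[(2R)-1-hydroxypropan-2-yl]carbamate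
Product: 30 tert-butyl N-[(2R)-1-iodopropan-2-yl]carbamate
Conditions: I2, PPh3, imidazole, CH2Cl2, 0 → 23 °C
Reagents that add atoms: iodine, II
Why: Appel-type iodination replaces the primary hydroxyl without touching the neighbouring stereocentre, the future C3 of ring A.

Step 18
Reactants: 28 1-(2-bromo-4,6-dihydroxyphenyl)ethan-1-one; 30 tert-butyl N-[(2R)-1-iodopropan-2-yl]carbamate
Product: 34 tert-butyl N-[(2R)-1-(2-acetyl-3,5-dihydroxyphenyl)propan-2-yl]carbamate, via alkylzinc iodide 31 (not isolated), via bis(trimethylsilyl) ether 32 (not isolated), via silylated coupling product 33 (not isolated)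
Conditions: 30, Zn dust (I2-activated), DMF, 23 °C; 28, N,O-bis(trimethylsilyl)acetamide, THF, 23 °C; combine, Pd2(dba)3 (2.5 mol%), SPhos (10 mol%), 50 °C; then K2CO3, MeOH, 23 °C
Reagents that add atoms: none
Why: Negishi coupling of the β-amidoalkylzinc iodide with the aryl bromide activated by its ortho acetyl group joins the sp3 carbon to the ring without touching the stereocentre, the phenols being masked in situ as silyl ethers so that they cannot protonate the zinc reagent.

Step 19
Reactants: 34 tert-butyl N-[(2R)-1-(2-acetyl-3,5-dihydroxyphenyl)propan-2-yl]carbamate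
Product: 35 tert-butyl N-[(2R)-1-(2-acetyl-3,5-dihydroxy-4-iodophenyl)propan-2-yl]carbamate
Conditions: I2 (0.4 equiv), HIO3 (0.2 equiv), EtOH/H2O, 23 °C
Reagents that add atoms: iodine, II; iodic acid, O[I](=O)=O
Why: Electrophilic iodination of a 4-acylresorcinol goes to the carbon between the two hydroxyl groups, as known for 2,4-dihydroxyacetophenone under these conditions, which places iodine at the future C7 of ring A.

Step 20
Reactants: 35 tert-butyl N-[(2R)-1-(2-acetyl-3,5-dihydroxy-4-iodophenyl)propan-2-yl]carbamate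
Product: 36 tert-butyl N-[(2R)-1-[2-acetyl-3-hydroxy-4-iodo-5-(methoxymethoxy)phenyl]propan-2-yl]carbamate
Conditions: MOMCl (1.1 equiv), i-Pr2NEt, CH2Cl2, 0 °C
Reagents that add atoms: chloromethyl methyl ether, COCCl
Why: O-Alkylation under mild amine base takes only the hydroxyl para to the acetyl group, because the ortho hydroxyl is tied up in a hydrogen bond to the ketone, which is the classical way to tell the two oxygens of a 2,4-dihydroxyacetophenone apart.

Step 21
Reactants: 36 tert-butyl N-[(2R)-1-[2-acetyl-3-hydroxy-4-iodo-5-(methoxymethoxy)phenyl]propan-2-yl]carbamate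
Product: 37 tert-butyl N-[(2R)-1-[2-acetyl-4-iodo-3-methoxy-5-(methoxymethoxy)phenyl]propan-2-yl]carbamate
Conditions: MeI, K2CO3, DMF, 40 °C
Reagents that add atoms: iodomethane, CI
Why: Williamson methylation of the remaining chelated phenol sets the C8 methyl ether of ring A, carbonate being too weak to alkylate the carbamate nitrogen or the ketone.

Step 22
Reactants: 37 tert-butyl N-[(2R)-1-[2-acetyl-4-iodo-3-methoxy-5-(methoxymethoxy)phenyl]propan-2-yl]carbamate; 10 2-(ClNap)-4,4,5,5-tetramethyl-1,3,2-dioxaborolane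
Product: 38 tert-butyl N-[(2R)-1-[2-acetyl-4-(ClNap)-3-methoxy-5-(methoxymethoxy)phenyl]propan-2-yl]carbamate
Conditions: Pd(PPh3)4 (10 mol%), K3PO4, DME/H2O (4:1), 85 °C
Reagents that add atoms: none
Why: Suzuki–Miyaura coupling with Pd(PPh3)4 (zerovalent palladium) inserts only into the C–I bond between the two ether oxygens and leaves the naphthyl chloride alone, giving the hindered biaryl that holds the C7–naphthalene bond of ring A.

Step 23
Reactants: 38 tert-butyl N-[(2R)-1-[2-acetyl-4-(ClNap)-3-methoxy-5-(methoxymethoxy)phenyl]propan-2-yl]carbamate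
Product: 39 tert-butyl N-[(2R)-1-[2-acetyl-3-methoxy-5-(methoxymethoxy)-4-[5-methoxy-4-(methoxymethoxy)-7-methyl-3-(4,4,5,5-tetramethyl-1,3,2-dioxaborolan-2-yl)naphthalen-1-yl]phenyl]propan-2-yl]carbamate
Conditions: B2pin2, Pd2(dba)3 (2.5 mol%), XPhos (10 mol%), KOAc, 1,4-dioxane, 100 °C
Reagents that add atoms: bis(pinacolato)diboron, CC1(C)OB(OC1(C)C)B1OC(C)(C)C(C)(C)O1
Why: Miyaura borylation of an aryl chloride is feasible with a bulky dialkylbiarylphosphine on palladium, and the ketone, carbamate and acetals are inert to acetate base.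

**Union and deprotection (steps 24–26)**

Step 24
Reactants: 26 (1R,3R)-5-(ClNap)-8-hydroxy-1,3-dimethyl-2-(2-nitrobenzenesulfonyl)-1,2,3,4-tetrahydroisoquinolin-6-yl methanesulfonate; 39 ring A–naphthalene boronate
Product: 40 N-Ns 6-O-Ms coupled product, in which C3 of the naphthalene of 26 is bonded to C3 of the naphthalene of 39 (full name in the compound list)
Conditions: Pd(OAc)2 (5 mol%), SPhos (10 mol%), K3PO4, 1,4-dioxane/H2O (5:1), 80 °C
Reagents that add atoms: none
Why: Suzuki–Miyaura coupling of an electron-rich ortho-alkoxy aryl chloride is within the scope of this ligand, while the aryl mesylate, the sulfonamide and the free phenol are not touched at this temperature.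

Step 25
Reactants: 40 N-Ns 6-O-Ms coupled product
Product: 42 ring B amine diol with Boc and MOM groups retained, via N-deprotected mesylate 41 (not isolated)
Conditions: PhSH (3 equiv), KOH (8 equiv), MeOH/THF (1:1), 60 °C, argon
Reagents that add atoms: none
Why: Thiolate adds to the nitroarene at the carbon bearing sulfur (Meisenheimer complex, nosyl cleavage with loss of SO2) to free the secondary amine, and hydroxide then cleaves the aryl methanesulfonate at sulfur under the same basic conditions, which the carbamate and acetals survive.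

Step 26
Reactants: 42 ring B amine diol with Boc and MOM groups retained
Product: 44 korundamine A, via amino ketone 43 (not isolated)
Conditions: HCl (3 M in MeOH), 40 °C; then aq. NaHCO3
Reagents that add atoms: none
Why: Acidic methanolysis removes the three methoxymethyl acetals and the Boc group, and the freed primary amine condenses with the ortho acetyl group to close the six-membered cyclic imine of ring A (3,4-dihydroisoquinoline formation), no stereocentre being affected.

**Compound list**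

1 | (E)-but-2-enoyl chloride | C/C=C/C(Cl)=O | starting material
2 | diethylamine | CCNCC | starting material
3 | (E)-N,N-diethylbut-2-enamide | C/C=C/C(=O)N(CC)CC | intermediate
4 | 1-bromo-3-methoxy-5-methylbenzene | COc1cc(C)cc(Br)c1 | starting material
5 | lithium 1-(diethylamino)buta-1,3-dien-1-olate | C=CC=C(O[Li])N(CC)CC | intermediate
6 | 8-methoxy-6-methylnaphthalen-1-ol | COc1cc(C)cc2cccc(O)c12 | intermediate
7 | 4-bromo-8-methoxy-6-methylnaphthalen-1-ol | COc1cc(C)cc2c(Br)ccc(O)c12 | intermediate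
8 | 4-bromo-2-chloro-8-methoxy-6-methylnaphthalen-1-ol | COc1cc(C)cc2c(Br)cc(Cl)c(O)c12 | intermediate
9 | 4-bromo-2-chloro-8-methoxy-1-(methoxymethoxy)-6-methylnaphthalene | COc1cc(C)cc2c(Br)cc(Cl)c(OCOC)c12 | intermediate
10 | 2-[3-chloro-5-methoxy-4-(methoxymethoxy)-7-methylnaphthalen-1-yl]-4,4,5,5-tetramethyl-1,3,2-dioxaborolane | COc1cc(C)cc2c(B3OC(C)(C)C(C)(C)O3)cc(Cl)c(OCOC)c12 | intermediate
11 | (S)-pent-4-yn-2-ol | C[C@H](O)CC#C | starting material
12 | 2-[(tert-butyldimethylsilyl)oxy]-N-methoxy-N-methylacetamide | CON(C)C(=O)CO[Si](C)(C)C(C)(C)C | starting material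
13 | lithium (2S)-5-lithiopent-4-yn-2-olate | C[C@H](O[Li])CC#C[Li] | intermediate
14 | (6S)-1-[(tert-butyldimethylsilyl)oxy]-6-hydroxyhept-3-yn-2-one | C[C@H](O)CC#CC(=O)CO[Si](C)(C)C(C)(C)C | intermediate
15 | (6S)-1,6-dihydroxyhept-3-yn-2-one | C[C@H](O)CC#CC(=O)CO | intermediate
16 | 5-[(2S)-2-hydroxypropyl]furan-3(2H)-one | C[C@H](O)CC1=CC(=O)CO1 | intermediate
17 | tert-butyl N-[(2-nitrophenyl)sulfonyl]carbamate | CC(C)(C)OC(=O)NS(=O)(=O)c1ccccc1[N+](=O)[O-] | starting material
18 | tert-butyl N-[(2-nitrophenyl)sulfonyl]-N-[(2R)-1-(4-oxo-4,5-dihydrofuran-2-yl)propan-2-yl]carbamate | C[C@@H](N(C(=O)OC(C)(C)C)S(=O)(=O)c1ccccc1[N+](=O)[O-])CC1=CC(=O)CO1 | intermediate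
19 | 2-nitro-N-[(2R)-1-(4-oxo-4,5-dihydrofuran-2-yl)propan-2-yl]benzenesulfonamide | C[C@@H](NS(=O)(=O)c1ccccc1[N+](=O)[O-])CC1=CC(=O)CO1 | intermediate
20 | N-[(2R)-1-(3-iodo-4-oxo-4,5-dihydrofuran-2-yl)propan-2-yl]-2-nitrobenzenesulfonamide | C[C@@H](NS(=O)(=O)c1ccccc1[N+](=O)[O-])CC1=C(I)C(=O)CO1 | intermediate
21 | N-[(2R)-1-[3-[3-chloro-5-methoxy-4-(methoxymethoxy)-7-methylnaphthalen-1-yl]-4-oxo-4,5-dihydrofuran-2-yl]propan-2-yl]-2-nitrobenzenesulfonamide | C[C@@H](NS(=O)(=O)c1ccccc1[N+](=O)[O-])CC1=C(c2cc(Cl)c(OCOC)c3c(OC)cc(C)cc23)C(=O)CO1 | intermediate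
22 | (S)-but-3-yn-2-ol | C[C@H](O)C#C | starting material
23 | N-[(2R)-but-3-yn-2-yl]-N-[(2R)-1-[3-[3-chloro-5-methoxy-4-(methoxymethoxy)-7-methylnaphthalen-1-yl]-4-oxo-4,5-dihydrofuran-2-yl]propan-2-yl]-2-nitrobenzenesulfonamide | C[C@@H](N([C@H](C)C#C)S(=O)(=O)c1ccccc1[N+](=O)[O-])CC1=C(c2cc(Cl)c(OCOC)c3c(OC)cc(C)cc23)C(=O)CO1 | intermediate
24 | lithium 5-[(2R)-2-[N-[(2R)-but-3-yn-2-yl]-2-nitrobenzenesulfonamido]propyl]-4-[3-chloro-5-methoxy-4-(methoxymethoxy)-7-methylnaphthalen-1-yl]furan-3-olate | C[C@@H](N([C@H](C)C#C)S(=O)(=O)c1ccccc1[N+](=O)[O-])Cc1occ(O[Li])c1-c1cc(Cl)c(OCOC)c2c(OC)cc(C)cc12 | intermediate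
25 | 5-[(2R)-2-[N-[(2R)-but-3-yn-2-yl]-2-nitrobenzenesulfonamido]propyl]-4-[3-chloro-5-methoxy-4-(methoxymethoxy)-7-methylnaphthalen-1-yl]furan-3-yl methanesulfonate | C[C@@H](N([C@H](C)C#C)S(=O)(=O)c1ccccc1[N+](=O)[O-])Cc1occ(OS(C)(=O)=O)c1-c1cc(Cl)c(OCOC)c2c(OC)cc(C)cc12 | intermediate
26 | (1R,3R)-5-[3-chloro-5-methoxy-4-(methoxymethoxy)-7-methylnaphthalen-1-yl]-8-hydroxy-1,3-dimethyl-2-(2-nitrobenzenesulfonyl)-1,2,3,4-tetrahydroisoquinolin-6-yl methanesulfonate | COc1cc(C)cc2c(-c3c(OS(C)(=O)=O)cc(O)c4c3C[C@@H](C)N(S(=O)(=O)c3ccccc3[N+](=O)[O-])[C@@H]4C)cc(Cl)c(OCOC)c12 | intermediate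
27 | 5-bromobenzene-1,3-diol | Oc1cc(O)cc(Br)c1 | starting material
28 | 1-(2-bromo-4,6-dihydroxyphenyl)ethan-1-one | CC(=O)c1c(O)cc(O)cc1Br | intermediate
29 | tert-butyl N-[(2R)-1-hydroxypropan-2-yl]carbamate (N-Boc-D-alaninol) | C[C@@H](NC(=O)OC(C)(C)C)CO | starting material
30 | tert-butyl N-[(2R)-1-iodopropan-2-yl]carbamate | C[C@@H](NC(=O)OC(C)(C)C)CI | intermediate
31 | [(2R)-2-[(tert-butoxycarbonyl)amino]propyl]zinc iodide | C[C@@H](NC(=O)OC(C)(C)C)C[Zn]I | intermediate
32 | 1-[2-bromo-4,6-bis(trimethylsilyloxy)phenyl]ethan-1-one | CC(=O)c1c(O[Si](C)(C)C)cc(O[Si](C)(C)C)cc1Br | intermediate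
33 | tert-butyl N-[(2R)-1-[2-acetyl-3,5-bis(trimethylsilyloxy)phenyl]propan-2-yl]carbamate | CC(=O)c1c(O[Si](C)(C)C)cc(O[Si](C)(C)C)cc1C[C@@H](C)NC(=O)OC(C)(C)C | intermediate
34 | tert-butyl N-[(2R)-1-(2-acetyl-3,5-dihydroxyphenyl)propan-2-yl]carbamate | CC(=O)c1c(O)cc(O)cc1C[C@@H](C)NC(=O)OC(C)(C)C | intermediate
35 | tert-butyl N-[(2R)-1-(2-acetyl-3,5-dihydroxy-4-iodophenyl)propan-2-yl]carbamate | CC(=O)c1c(O)c(I)c(O)cc1C[C@@H](C)NC(=O)OC(C)(C)C | intermediate
36 | tert-butyl N-[(2R)-1-[2-acetyl-3-hydroxy-4-iodo-5-(methoxymethoxy)phenyl]propan-2-yl]carbamate | CC(=O)c1c(O)c(I)c(OCOC)cc1C[C@@H](C)NC(=O)OC(C)(C)C | intermediate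
37 | tert-butyl N-[(2R)-1-[2-acetyl-4-iodo-3-methoxy-5-(methoxymethoxy)phenyl]propan-2-yl]carbamate | CC(=O)c1c(OC)c(I)c(OCOC)cc1C[C@@H](C)NC(=O)OC(C)(C)C | intermediate
38 | tert-butyl N-[(2R)-1-[2-acetyl-4-[3-chloro-5-methoxy-4-(methoxymethoxy)-7-methylnaphthalen-1-yl]-3-methoxy-5-(methoxymethoxy)phenyl]propan-2-yl]carbamate | CC(=O)c1c(OC)c(-c2cc(Cl)c(OCOC)c3c(OC)cc(C)cc23)c(OCOC)cc1C[C@@H](C)NC(=O)OC(C)(C)C | intermediate
39 | tert-butyl N-[(2R)-1-[2-acetyl-3-methoxy-5-(methoxymethoxy)-4-[5-methoxy-4-(methoxymethoxy)-7-methyl-3-(4,4,5,5-tetramethyl-1,3,2-dioxaborolan-2-yl)naphthalen-1-yl]phenyl]propan-2-yl]carbamate | CC(=O)c1c(OC)c(-c2cc(B4OC(C)(C)C(C)(C)O4)c(OCOC)c3c(OC)cc(C)cc23)c(OCOC)cc1C[C@@H](C)NC(=O)OC(C)(C)C | intermediate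
40 | tert-butyl N-[(2R)-1-[2-acetyl-4-[3-[4-[(1R,3R)-8-hydroxy-6-(methanesulfonyloxy)-1,3-dimethyl-2-(2-nitrobenzenesulfonyl)-1,2,3,4-tetrahydroisoquinolin-5-yl]-8-methoxy-1-(methoxymethoxy)-6-methylnaphthalen-2-yl]-5-methoxy-4-(methoxymethoxy)-7-methylnaphthalen-1-yl]-3-methoxy-5-(methoxymethoxy)phenyl]propan-2-yl]carbamate | COc1cc(C)cc2c(-c3c(OS(C)(=O)=O)cc(O)c4c3C[C@@H](C)N(S(=O)(=O)c3ccccc3[N+](=O)[O-])[C@@H]4C)cc(-c3cc(-c4c(OC)c(C(C)=O)c(C[C@@H](C)NC(=O)OC(C)(C)C)cc4OCOC)c4cc(C)cc(OC)c4c3OCOC)c(OCOC)c12 | intermediate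
41 | tert-butyl N-[(2R)-1-[2-acetyl-4-[3-[4-[(1R,3R)-8-hydroxy-6-(methanesulfonyloxy)-1,3-dimethyl-1,2,3,4-tetrahydroisoquinolin-5-yl]-8-methoxy-1-(methoxymethoxy)-6-methylnaphthalen-2-yl]-5-methoxy-4-(methoxymethoxy)-7-methylnaphthalen-1-yl]-3-methoxy-5-(methoxymethoxy)phenyl]propan-2-yl]carbamate | COc1cc(C)cc2c(-c3c(OS(C)(=O)=O)cc(O)c4c3C[C@@H](C)N[C@@H]4C)cc(-c3cc(-c4c(OC)c(C(C)=O)c(C[C@@H](C)NC(=O)OC(C)(C)C)cc4OCOC)c4cc(C)cc(OC)c4c3OCOC)c(OCOC)c12 | intermediate
42 | tert-butyl N-[(2R)-1-[2-acetyl-4-[3-[4-[(1R,3R)-6,8-dihydroxy-1,3-dimethyl-1,2,3,4-tetrahydroisoquinolin-5-yl]-8-methoxy-1-(methoxymethoxy)-6-methylnaphthalen-2-yl]-5-methoxy-4-(methoxymethoxy)-7-methylnaphthalen-1-yl]-3-methoxy-5-(methoxymethoxy)phenyl]propan-2-yl]carbamate | COc1cc(C)cc2c(-c3c(O)cc(O)c4c3C[C@@H](C)N[C@@H]4C)cc(-c3cc(-c4c(OC)c(C(C)=O)c(C[C@@H](C)NC(=O)OC(C)(C)C)cc4OCOC)c4cc(C)cc(OC)c4c3OCOC)c(OCOC)c12 | intermediate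
43 | 1-[6-[(2R)-2-aminopropyl]-3-[3-[4-[(1R,3R)-6,8-dihydroxy-1,3-dimethyl-1,2,3,4-tetrahydroisoquinolin-5-yl]-1-hydroxy-8-methoxy-6-methylnaphthalen-2-yl]-4-hydroxy-5-methoxy-7-methylnaphthalen-1-yl]-4-hydroxy-2-methoxyphenyl]ethan-1-one | COc1cc(C)cc2c(-c3c(O)cc(O)c4c3C[C@@H](C)N[C@@H]4C)cc(-c3cc(-c4c(OC)c(C(C)=O)c(C[C@@H](C)N)cc4O)c4cc(C)cc(OC)c4c3O)c(O)c12 | intermediate
44 | korundamine A | COc1c2c(cc(O)c1-c1cc(-c3cc(-c4c(O)cc(O)c5c4C[C@@H](C)N[C@@H]5C)c4cc(C)cc(OC)c4c3O)c(O)c3c(OC)cc(C)cc13)C[C@@H](C)N=C2C | target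

**Step count and risk**

Total step count: 26. Longest linear sequence: 13 steps (steps 1–6, 12–15, 24–26).

Steps most likely to fail:

Step 15. The arene oxide may open toward C7, so that the oxygen ends next to C6 and not next to the ring fusion. The trisubstituted, sulfonyloxy-deactivated furan may also attack too slowly, so that hydration of the alkyne competes. The fallback builds ring B by classical isoquinoline chemistry; it sets out from 34 and returns at 42. Double O-benzylation of 34 (BnBr, K2CO3, DMF, 60 °C) would give tert-butyl N-[(2R)-1-[2-acetyl-3,5-bis(benzyloxy)phenyl]propan-2-yl]carbamate F1. TFA would remove the carbamate and the amine would close on the ketone to (3R)-6,8-bis(benzyloxy)-1,3-dimethyl-3,4-dihydroisoquinoline F2. Reduction with LiAlH4/AlMe3 in THF at −78 °C, a combination known to favour the 1,3-trans isomer of such imines (NaBH4 gives cis), should give (1R,3R)-6,8-bis(benzyloxy)-1,3-dimethyl-1,2,3,4-tetrahydroisoquinoline F3. N-Benzylation (BnBr, K2CO3, MeCN) gives the N-benzyl amine F4. Iodination para to the C8 ether (NIS, cat. TFA, MeCN) gives the 5-iodide F5. Suzuki coupling with 10 (Pd(PPh3)4, K3PO4, DME/H2O) gives the 5-naphthyl tetrahydroisoquinoline F6. A second Suzuki coupling with 39 (Pd(OAc)2, SPhos, K3PO4) gives the tribenzyl coupled product F7. Hydrogenolysis (H2, Pd(OH)2/C, EtOAc/MeOH) removes the three benzyl groups and delivers 42.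

Step 13. The redox condensation may stall because both the sulfonamide carbon and the carbinol are secondary, with the betaine consumed unproductively or the activated alcohol eliminating. The fallback replaces in situ activation by a classical two-component alkylation; it sets out from 21 and 22 and returns at 23. Alcohol 22 is converted (MsCl, Et3N, CH2Cl2, 0 °C) into (2S)-but-3-yn-2-yl methanesulfonate F8. The caesium salt of 21 (Cs2CO3, DMF, 40 °C) then displaces the propargylic mesylate by SN2 with inversion, the sulfonamide being deprotonated in preference to the furanone.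

Step 12. Base-induced enolisation and decomposition of the iodofuranone, which has no substituent at C2, may outrun transmetallation of the peri-hindered boronate. The fallback is a base-free Stille coupling; it sets out from 9 and returns at 21. Stannylation of 9 with hexabutylditin (Pd(PPh3)4, toluene, 110 °C, C–Br selective) gives tributyl[3-chloro-5-methoxy-4-(methoxymethoxy)-7-methylnaphthalen-1-yl]stannane F9, which is coupled with 20 (Pd(PPh3)4, CuI, DMF, 60 °C).

Further compounds
F1 | step 15 | tert-butyl N-[(2R)-1-[2-acetyl-3,5-bis(benzyloxy)phenyl]propan-2-yl]carbamate | CC(=O)c1c(OCc2ccccc2)cc(OCc2ccccc2)cc1C[C@@H](C)NC(=O)OC(C)(C)C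
F2 | step 15 | (3R)-6,8-bis(benzyloxy)-1,3-dimethyl-3,4-dihydroisoquinoline | CC1=N[C@H](C)Cc2cc(OCc3ccccc3)cc(OCc3ccccc3)c12
F3 | step 15 | (1R,3R)-6,8-bis(benzyloxy)-1,3-dimethyl-1,2,3,4-tetrahydroisoquinoline | C[C@@H]1Cc2cc(OCc3ccccc3)cc(OCc3ccccc3)c2[C@@H](C)N1
F4 | step 15 | (1R,3R)-2-benzyl-6,8-bis(benzyloxy)-1,3-dimethyl-1,2,3,4-tetrahydroisoquinoline | C[C@@H]1Cc2cc(OCc3ccccc3)cc(OCc3ccccc3)c2[C@@H](C)N1Cc1ccccc1
F5 | step 15 | (1R,3R)-2-benzyl-6,8-bis(benzyloxy)-5-iodo-1,3-dimethyl-1,2,3,4-tetrahydroisoquinoline | C[C@@H]1Cc2c(I)c(OCc3ccccc3)cc(OCc3ccccc3)c2[C@@H](C)N1Cc1ccccc1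
F6 | step 15 | (1R,3R)-2-benzyl-6,8-bis(benzyloxy)-5-[3-chloro-5-methoxy-4-(methoxymethoxy)-7-methylnaphthalen-1-yl]-1,3-dimethyl-1,2,3,4-tetrahydroisoquinoline | C[C@@H]1Cc2c(-c3cc(Cl)c(OCOC)c4c(OC)cc(C)cc34)c(OCc3ccccc3)cc(OCc3ccccc3)c2[C@@H](C)N1Cc1ccccc1
F7 | step 15 | tert-butyl N-[(2R)-1-[2-acetyl-4-[3-[4-[(1R,3R)-2-benzyl-6,8-bis(benzyloxy)-1,3-dimethyl-1,2,3,4-tetrahydroisoquinolin-5-yl]-8-methoxy-1-(methoxymethoxy)-6-methylnaphthalen-2-yl]-5-methoxy-4-(methoxymethoxy)-7-methylnaphthalen-1-yl]-3-methoxy-5-(methoxymethoxy)phenyl]propan-2-yl]carbamate | C[C@@H]1Cc2c(-c3cc(-c4cc(-c5c(OC)c(C(C)=O)c(C[C@@H](C)NC(=O)OC(C)(C)C)cc5OCOC)c5cc(C)cc(OC)c5c4OCOC)c(OCOC)c4c(OC)cc(C)cc34)c(OCc3ccccc3)cc(OCc3ccccc3)c2[C@@H](C)N1Cc1ccccc1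
F8 | step 13 | (2S)-but-3-yn-2-yl methanesulfonate | C[C@H](OS(C)(=O)=O)C#C
F9 | step 12 | tributyl[3-chloro-5-methoxy-4-(methoxymethoxy)-7-methylnaphthalen-1-yl]stannane | CCCC[Sn](CCCC)(CCCC)c1cc(Cl)c(OCOC)c2c(OC)cc(C)cc12
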